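The runs were computed for an exercise; scatter was added.

**Late slope.** Late in the west run J stood still while Z kept climbing, so I turned the question round and asked what would have to hold for Z to overtake J by 15 d in the new flask of D, Q and X.

| flask | D | Q | X | remark | time |
|---|---|---|---|---|---|
| west | 2 M | 0.74 equiv | 0.60 M | run made earlier |  |
| flask | 2.0 M | 1.10 equiv | 0.600 M |  | 15 d |

- west (time / d: Z / %, J / %): 1.67: 3.8, 37.6; 5.00: 4.2, 51.7; 8.00: 7.9, 53.0; 12.0: 10.0, 49.0; 20.0: 14.8, 49.9

(each reading ± 1 percentage point)

- ratio of Z to J at 2.0 h
- ratio of Z to J at 15 d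
- which of Z and J there is more of at 15 d

- the numbers in the tables scatter by 1 percentage point (one standard deviation)

**The count.** From 5.00 d to 20.0 d the west Z gained 0.00707 d⁻¹ as a fraction of the D charged, while J averaged 50.9%, and I held J at that level for the new flask. This flask differs from west in Q, 1.10 equiv against 0.74 equiv, and I assumed that Z's gain grows in proportion, which gave 0.0105 d⁻¹. At that gain Z needs 48.5 d to climb to J's level, longer than the 15 d of the run. The crossing count, the run time divided by that climbing time, is 0.310. In this reckoning Z leads where the count reaches one, and the flask stood short of that by a factor 3.23, so I committed to J leading with a ratio near 0.310 at 15 d. The first reading, at 1.67 d, gave me no ground for 2.0 h.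

**The forecast.** The forecast gave 0.05 at 2.0 h, 0.23 at 15 d and J ahead, holding that “excess Q should push J to about 70%”. I kept J at the west level instead, so my ratio stood above its own.

**The result.** The flask gave 0.00754 at 2.0 h and 0.342 at 15 d, with 44.7% of J against 15.3% of Z, so J led.

    D ⇌ J (K = 2.10, k = 0.0180 h⁻¹)
    X + L → Z (k = 0.0130 L mol⁻¹ h⁻¹)
    E → G (k = 8.90 × 10⁻⁴ h⁻¹)
    D + Q ⇌ L (K = 0.220 L mol⁻¹, k = 0.00820 L mol⁻¹ h⁻¹)
    L ⇌ E (K = 1.70, k = 0.0230 h⁻¹)

In this flask L went on to E with a forward half-life of 1.3 d, shorter than the 3.7 d of its path with X to Z, counted with X as charged. At the end of this flask X stood at 49.0% of its charge and L at 6.12%, and the ratio of 0.342 stood against my count of 0.310. The neighbour charged with 2.4 M of X carries a count of 1.24 if I take Z's gain in proportion to X as well and hold J at the same level, and it ended at a ratio of 1.16, with 35.1% of J against 40.7% of Z; J and Z hold the same at 15 d at 3.30 times this flask's X.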